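The data come from a simulation with constants of no real substance.

4 questions are asked about the beta flask, and they turn on one quantity that can be read from the runs so far.

in all of them: starting material 16 mM

| flask | reagent | second substrate | protic impurity | remark | time |
|---|---|---|---|---|---|
| beta | 24 mM | 8 mM | 0.80 mM | the very flask that is asked about, followed so far |  |
| eta | 12 mM | 8 mM | 0.80 mM | run made earlier |  |
| flask | 24.0 mM | 8.00 mM | 0.800 mM |  | 6.0 d |

| run | time / h | target / % | starting material / % |
|---|---|---|---|
| beta | 20.0 | 67 | 2 |
| beta | 48.0 | 67 | 0 |
| beta | 96.0 | 67 | 0 |
| beta | 144 | 72 | 3 |
| eta | 5.00 | 30 | 54 |
| eta | 10.0 | 31 | 52 |
| eta | 15.0 | 33 | 55 |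
| eta | 20.0 | 30 | 53 |

(readings scatter by 2 percentage points)

- ochre: at 6.0 d add starting material, 50.0 % of the amount charged, then wait 3.0 d
- green: at 6.0 d add reagent, 50.0 % of the amount charged, then wait 3.0 d
- teal: change nothing and wait 3.0 d more
- grey: at 6.0 d take out 90 % of the target then present, then wait 3.0 d

- removed target is counted in
- on the list of suspects stand: second substrate + reagent -> second product; target <-> isomer of the product; 2 second substrate -> self-condensation product; second substrate + protic impurity -> quenched substrate; starting material + reagent -> target
- additions bring no volume worth counting

1. target, in percent of the starting material first charged, at 6.0 d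
2. which option adds most target ("none" when 2 percentage points or less is all one gets) (ochre / green / teal / grey / none)
3. target present, with what was taken out counted in, in percent of the starting material first charged, after teal
4. target present, with what was taken out counted in, in percent of the starting material first charged, after grey

At first the beta readings do not seem to fit together: the starting material reads 0 % at 48.0 h, yet the target reads 67 %, so about a third of what was consumed is not target. Replace each curve by its mean. The beta run averages 68.3 % target with 1.25 % starting material, which gives 0.691. This is the target share, the target as a fraction of the starting material consumed. The mean costs little, because the furthest beta reading lies 3.7 percentage points from it, less than two standard deviations.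

The eta run, charged with half the reagent of the beta run, stalls at lower conversion and still gives 0.667. I read this as target and isomer of the product in equilibrium, which is thermodynamic control of the pool.

So, taking the starting material as consumed, I reckon the target in the beta flask at 6.0 d at 69.1 %, and the same after teal. Grey takes out 90 % of the target, and the rest of the pool returns to the same share, so the total becomes 88.3 %. The 3.0 d allowed is longer than the 5.00 h by which the eta target already stood level.

The forecast gives 68 % at 6.0 d, 68 % after teal and 87 % after grey, slightly below mine, and chooses grey, holding that the “flat plateau argues for reversibility rather than decay”.

The beta flask gives 69.0 %, then 69.0 % after teal and 88.2 % after grey, so grey adds most, 19 points.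

second substrate + reagent → second product (k = 0.0212 L mol⁻¹ s⁻¹); target ⇌ isomer of the product (K = 0.450, k = 3.04 × 10⁻⁵ s⁻¹); 2 second substrate → self-condensation product (k = 0.00135 L mol⁻¹ s⁻¹); second substrate + protic impurity → quenched substrate (k = 0.159 L mol⁻¹ s⁻¹); starting material + reagent → target (k = 0.0122 L mol⁻¹ s⁻¹) The relaxation half-life of target and isomer of the product, both ways together, is 1.97 h, short against 3.0 d. The target share also prices ochre: 4.15 % of the charged reagent is still free at 144 h, which predicts 4.3 points against the 4.3 points ochre adds. The neighbour with 20 mM of second substrate keeps 40 % of its starting material, so the share predicts 41.5 %, and that flask holds 41.7 % target.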